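## Structural features

Pentabromopseudilin is a biaryl without stereocenters. Ring A is a phenol (C1 to C6: C1 carries the pyrrole, C2 the hydroxyl, C3 and C5 bromine, C4 and C6 hydrogen). Ring B is a 1H-pyrrole (N1', C2' bonded to C1, bromine on C3', C4' and C5'). The rings are joined by the single C1–C2' bond, which lies ortho to the hydroxyl group; the axis is not a stable stereogenic element. Every position of both rings that is activated towards electrophiles holds bromine, so ring B can be brominated exhaustively. Once in place, the five C–Br bonds rule out low-valent metals, alkyllithium reagents and hydrogenation. Before bromination the NH-pyrrole is electron-rich and sensitive to acid and air, and both OH and NH are acidic. The real difficulty is the C1–C2' bond: it unites two carbons that are both nucleophilic positions of π-excessive rings, inside the contiguous C1/C2/C3 array of ring A (heteroaryl, oxygen, bromine). The key step exploits the fact that the C3(Br)–C4(H)–C5(Br)–C6(H) half of ring A has exactly the substitution of diene carbons C3 to C6 of 3,5-dibromo-2-pyrone, while the C1–C2 edge, carrying pyrrole and oxygen, is a polarised two-carbon unit at the oxidation level of an alkyne.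

## Logic of the disconnections

In one sentence: ring A of 8 is built onto a finished pyrrole by [4+2] cycloaddition of alkyne 5 with pyrone 6 and loss of carbon dioxide. This sentence does not describe a biaryl cross-coupling followed by bromination, which is the route most chemists would draw first.

11 to 9: the O–Si bond at C2 and the N1'–CH2 bond are cut, both protecting groups in one fluoride operation (through 10). Deprotection is placed last because in 9 every nucleophilic carbon is already substituted, so the formaldehyde released from nitrogen cannot add back. The forward step must spare five C–Br bonds, which fluoride does.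

9 to 8: the three C–Br bonds at C3', C4' and C5' are cut. All open positions of ring B are to be filled, so no regiochemical question arises, and the open positions of ring A (C4, C6) are meta to oxygen. The demand is that ring A already carries its two bromines, which the next disconnection supplies by construction.

8 to 5 and 6 (key disconnection): the C1–C6 and C2–C3 bonds of ring A are cut, with carbon dioxide added back across C3 and C6 to give bicycle 7 and then diene 6. This removes the whole of ring A with its oxygen, both bromines and the biaryl junction, and leaves a purchasable diene and a two-carbon dienophile on a simple pyrrole. The forward step needs one orientation, oxygen next to the C3 bromine, and a dienophile that survives heating.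

5 to 2: the O–Si bond, the triple bond and the C2'–C(alkyne) bond are cut. The oxygen-bearing alkyne carbon is the former ester carbon, and the other alkyne carbon is inserted as a carbenoid with 1,2-shift of the pyrrole (through 3 and 4). The gain is a commercial pyrrole ester in place of an ynol ether. The demand is a nitrogen substituent that tolerates lithium amides and alkyllithiums.

2 to 1: the N1'–CH2 bond is cut, giving the commercial ester 1. The group chosen must survive strong base and 110 °C and leave with fluoride.

## Other disconnections considered

Alternative 1: the first that comes to mind is to cut the C1–C2' biaryl bond. The forward key step would be a Suzuki–Miyaura coupling of (1-tert-butoxycarbonylpyrrol-2-yl)boronic acid A1 with 2-bromoanisole A2 (Pd(PPh3)4, aqueous Na2CO3) to give biaryl A3. Removal of the carbamate and the methyl ether would give 2-(1H-pyrrol-2-yl)phenol A4, and five equivalents of electrophilic bromine would give 11. It is short, but it is the conventional route. No C–Br bond can be present during the palladium step, so all five halogens fall on one late bromination of an oxidisable hydroxyphenylpyrrole, and 2-pyrrolylboronic acids are prone to protodeboronation. The chosen plan places the two ring A bromines and the oxygen by construction and needs no metal catalyst.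

Alternative 2: ring B could be closed last at nitrogen. The forward key step would be a Paal–Knorr condensation of the 1,4-dicarbonyl compound A5 with ammonia to give 2-(3,5-dibromo-2-methoxyphenyl)-1H-pyrrole A6, followed by bromination of ring B and ether cleavage. The closure is the usual one at the heteroatom. A5 needs several steps of its own (an acyl anion addition or an enolate alkylation with later release of the aldehyde). The methyl ether must finally be cleaved with a strong Lewis acid in the presence of the sensitive pyrrole. The step economy is worse and the difficulty is only moved into the synthesis of A5.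

Alternative 3: the biomimetic union of like polarity would cut C1–C2' oxidatively. The forward key step would be a one-electron oxidative cross-coupling of 2,4-dibromophenol A7 with 2,3,4-tribromo-1H-pyrrole A8, giving 11 in one step. Nothing in either substrate favours C–C bonding at the phenol ortho carbon over C–O coupling, or cross-coupling over dimerisation of the phenoxyl radical. A8 is an unstable pyrrole with one open α position. Selectivity would rest on the oxidant alone, whereas in the chosen plan the orientation follows from the polarisation of both cycloaddition partners.

Key step: step 3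

Assumption: 3,5-dibromo-2H-pyran-2-one (6) is taken as purchasable; it is otherwise available in one step from coumalic acid by bromodecarboxylation.

## Route

Step 1
Reactants: 1 methyl 1H-pyrrole-2-carboxylate
Product: 2 methyl 1-{[2-(trimethylsilyl)ethoxy]methyl}-1H-pyrrole-2-carboxylate
Conditions: NaH, SEMCl, DMF, 0 °C to rt
Reagents that add atoms: 2-(trimethylsilyl)ethoxymethyl chloride (SEMCl), C[Si](C)(C)CCOCCl
Why: N-alkylation of the sodium pyrrolide, whose NH is acidified by the ester; the SEM group tolerates lithium amides, alkyllithiums and heat and leaves with fluoride.

Step 2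
Reactants: 2 methyl 1-{[2-(trimethylsilyl)ethoxy]methyl}-1H-pyrrole-2-carboxylate
Product: 5 2-[2-(triisopropylsilyloxy)ethynyl]-1-{[2-(trimethylsilyl)ethoxy]methyl}-1H-pyrrole, via lithium dibromoenolate 3 (not isolated), via lithium ynolate 4 (not isolated)
Conditions: CH2Br2, lithium 2,2,6,6-tetramethylpiperidide (LiTMP), THF, −78 °C; n-BuLi, −78 to 0 °C; TIPSOTf, −78 to 0 °C
Reagents that add atoms: dibromomethane, BrCBr; triisopropylsilyl trifluoromethanesulfonate (TIPSOTf), CC(C)[Si](C(C)C)(C(C)C)OS(=O)(=O)C(F)(F)F
Why: Kowalski ynolate synthesis with O-silylation: dibromomethyllithium adds to the ester to give enolate 3, bromine–lithium exchange and 1,2-shift of the pyrrolyl group (carbenoid rearrangement, well behaved for aryl esters) give ynolate 4, and the bulky, hard silyl triflate reacts at oxygen to give the siloxyalkyne.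

Step 3
Reactants: 5 2-[2-(triisopropylsilyloxy)ethynyl]-1-{[2-(trimethylsilyl)ethoxy]methyl}-1H-pyrrole; 6 3,5-dibromo-2H-pyran-2-one
Product: 8 2-[3,5-dibromo-2-(triisopropylsilyloxy)phenyl]-1-{[2-(trimethylsilyl)ethoxy]methyl}-1H-pyrrole, via bicyclic lactone 7 (not isolated)
Conditions: PhMe, 110 °C, sealed tube, Ar
Reagents that add atoms: none
Why: This is the pyrone–alkyne benzannulation, an inverse-electron-demand Diels–Alder reaction of a 2-pyrone with a heteroatom-substituted alkyne followed by retro-[4+2] loss of CO2. The oxygen lone pair of 5 raises the alkyne HOMO and concentrates it on the carbon that carries the pyrrole, while the lactone carbonyl and the two bromines of 6 lower the diene LUMO and place its largest coefficient at C6, the terminus of the vinylogous ester. Bond formation should therefore be asynchronous: the pyrrole-bearing alkyne carbon attacks C6 of 6 and the developing silyl ketenium carbon is captured by C3 of the dienolate, giving bicycle 7 with the oxygen-bearing carbon on the brominated bridgehead. Ring A is thus closed as a six-membered carbocycle by an intermolecular [4+2] closure that forms its C1–C6 and C2–C3 bonds, and the cycloreversion of 7 that expels CO2 is driven by aromatisation and should be faster than the cycloaddition at this temperature. The two bridgehead stereocenters of 7 are erased in that step, so no stereocontrol is needed. The one selectivity required is the orientation, silyloxy next to the C3 bromine; it rests on the match of polarised termini, and the opposing donor effect of the N-alkylpyrrole is weaker than that of an oxygen directly on the triple bond (electrophiles add to 1-aryl-2-alkoxyalkynes at the aryl-bearing carbon). The triisopropylsilyl group has no hydrogen to lose in a retro-ene reaction (the path by which ethyl ynol ethers give ketenes near this temperature) and it slows the 1,3-shift of silicon to carbon; the C–Br bonds are safe because neither metal nor base is present.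

Step 4
Reactants: 8 2-[3,5-dibromo-2-(triisopropylsilyloxy)phenyl]-1-{[2-(trimethylsilyl)ethoxy]methyl}-1H-pyrrole
Product: 9 2,3,4-tribromo-5-[3,5-dibromo-2-(triisopropylsilyloxy)phenyl]-1-{[2-(trimethylsilyl)ethoxy]methyl}-1H-pyrrole
Conditions: NBS (3.1 equiv), THF, −78 to 0 °C, dark
Reagents that add atoms: N-bromosuccinimide (NBS), O=C1CCC(=O)N1Br
Why: Electrophilic aromatic bromination at the three open positions of the N-alkylpyrrole, which is far more reactive than ring A (two bromines, open positions C4 and C6 meta to oxygen); the substitution is exhaustive, so no regiochemical question arises, and silyl ether and SEM group tolerate NBS.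

Step 5
Reactants: 9 2,3,4-tribromo-5-[3,5-dibromo-2-(triisopropylsilyloxy)phenyl]-1-{[2-(trimethylsilyl)ethoxy]methyl}-1H-pyrrole
Product: 11 pentabromopseudilin [2,4-dibromo-6-(3,4,5-tribromo-1H-pyrrol-2-yl)phenol], via N-SEM phenoxide 10 (not isolated)
Conditions: TBAF (excess), THF, rt to 50 °C; 1 M HCl work-up
Reagents that add atoms: none
Why: Fluoride desilylation: the aryl silyl ether of the acidic dibromophenol falls first, then attack of fluoride on the trimethylsilyl group fragments the SEM group to ethylene, formaldehyde and the stabilised tribromopyrrolide, a good leaving group. No nucleophilic ring carbon is left open, so formaldehyde cannot add back, and the C–Br bonds are inert to fluoride.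

## Compound list

1 | methyl 1H-pyrrole-2-carboxylate | COC(=O)c1ccc[nH]1 | starting material
2 | methyl 1-{[2-(trimethylsilyl)ethoxy]methyl}-1H-pyrrole-2-carboxylate | COC(=O)c1cccn1COCC[Si](C)(C)C | intermediate
3 | lithium 2,2-dibromo-1-(1-{[2-(trimethylsilyl)ethoxy]methyl}-1H-pyrrol-2-yl)ethen-1-olate | [Li]OC(=C(Br)Br)c1cccn1COCC[Si](C)(C)C | intermediate (not isolated)
4 | lithium 2-(1-{[2-(trimethylsilyl)ethoxy]methyl}-1H-pyrrol-2-yl)ethyn-1-olate | [Li]OC#Cc1cccn1COCC[Si](C)(C)C | intermediate (not isolated)
5 | 2-[2-(triisopropylsilyloxy)ethynyl]-1-{[2-(trimethylsilyl)ethoxy]methyl}-1H-pyrrole | CC(C)[Si](OC#Cc1cccn1COCC[Si](C)(C)C)(C(C)C)C(C)C | intermediate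
6 | 3,5-dibromo-2H-pyran-2-one | O=C1OC=C(Br)C=C1Br | starting material
7 | 4,7-dibromo-5-(triisopropylsilyloxy)-6-(1-{[2-(trimethylsilyl)ethoxy]methyl}-1H-pyrrol-2-yl)-2-oxabicyclo[2.2.2]octa-5,7-dien-3-one (racemic; the bicycle allows only one relative configuration of the two bridgeheads) | O=C1OC2C(Br)=CC1(Br)C(O[Si](C(C)C)(C(C)C)C(C)C)=C2c1cccn1COCC[Si](C)(C)C | intermediate (not isolated)
8 | 2-[3,5-dibromo-2-(triisopropylsilyloxy)phenyl]-1-{[2-(trimethylsilyl)ethoxy]methyl}-1H-pyrrole | CC(C)[Si](Oc1c(Br)cc(Br)cc1-c1cccn1COCC[Si](C)(C)C)(C(C)C)C(C)C | intermediate
9 | 2,3,4-tribromo-5-[3,5-dibromo-2-(triisopropylsilyloxy)phenyl]-1-{[2-(trimethylsilyl)ethoxy]methyl}-1H-pyrrole | CC(C)[Si](Oc1c(Br)cc(Br)cc1-c1c(Br)c(Br)c(Br)n1COCC[Si](C)(C)C)(C(C)C)C(C)C | intermediate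
10 | 2,4-dibromo-6-(3,4,5-tribromo-1-{[2-(trimethylsilyl)ethoxy]methyl}-1H-pyrrol-2-yl)phenol (present as its tetrabutylammonium phenoxide) | Oc1c(Br)cc(Br)cc1-c1c(Br)c(Br)c(Br)n1COCC[Si](C)(C)C | intermediate (not isolated)
11 | pentabromopseudilin, 2,4-dibromo-6-(3,4,5-tribromo-1H-pyrrol-2-yl)phenol | Oc1c(Br)cc(Br)cc1-c1[nH]c(Br)c(Br)c1Br | target

## Step count and least certain steps

Total step count: 5. Longest linear sequence: 5 steps (1 to 2 to 5 to 8 to 9 to 11); 6 enters in step 3.

Step 3 (key step): the most likely failure is thermal decay of 5 outrunning the cycloaddition (1,3-shift of silicon to give a silylketene, or [2+2] dimerisation). A second risk is partial reversal of the orientation, because the pyrrole donor opposes the siloxy group. The fallback changes the dienophile from an alkyne to a ketene acetal. It sets out from 2. The carbenoid sequence of step 2 is run as far as ynolate 4, which is quenched with HCl in methanol to give methyl 2-(1-{[2-(trimethylsilyl)ethoxy]methyl}-1H-pyrrol-2-yl)acetate F1 (Kowalski homologation). Lithium diisopropylamide and TIPSOTf then give 1-methoxy-2-(1-{[2-(trimethylsilyl)ethoxy]methyl}-1H-pyrrol-2-yl)-1-(triisopropylsilyloxy)ethene F2 (either alkene geometry serves). F2 is a stronger nucleophile than 5 and is polarised in the same sense. Heating F2 with 6 should give Diels–Alder addition, loss of CO2 and loss of methanol from the acetal carbon, and so 8, where the fallback rejoins the route.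

Step 2: the likely failures are slow addition of the carbenoid to the electron-rich, vinylogous-carbamate-like ester, competing lithiation at the open α position of the pyrrole by excess alkyllithium, and hydrolysis of the siloxyalkyne during isolation (chromatography on base-washed silica is intended). The fallback reaches the same ynolate by oxidation and not by rearrangement. It sets out from 2. Reduction with i-Bu2AlH at −78 °C gives 1-{[2-(trimethylsilyl)ethoxy]methyl}-1H-pyrrole-2-carbaldehyde F3. The Ohira–Bestmann reagent (K2CO3, MeOH) gives 2-ethynyl-1-{[2-(trimethylsilyl)ethoxy]methyl}-1H-pyrrole F4. Deprotonation with LiN(SiMe3)2 and oxidation of the lithium acetylide with lithium tert-butyl peroxide gives ynolate 4, which is silylated as in step 2 to 5.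

Step 4: the likely failure is incomplete substitution at C3', which is flanked by the twisted ring A and its bulky silyl ether; acid-induced loss of a protecting group from traces of HBr is a lesser risk. The fallback reverses the order of the last two operations. It sets out from 8. TBAF (with ethylenediamine to trap formaldehyde) gives 2,4-dibromo-6-(1H-pyrrol-2-yl)phenol F5. Exhaustive bromination of this free, less hindered and more activated hydroxyphenylpyrrole with NBS or pyridinium tribromide then gives 11 directly.

Step 5: the likely failure is stalling of the SEM cleavage, either slow attack of fluoride on the trimethylsilyl group or retention of the N–CH2–O fragment. The fallback opens the SEM group by Lewis-acid ionisation. It sets out from 9. BF3·OEt2 in CH2Cl2, with loss of ethylene and Me3SiF and aqueous work-up, gives {2,3,4-tribromo-5-[3,5-dibromo-2-(triisopropylsilyloxy)phenyl]-1H-pyrrol-1-yl}methanol F6. Fluoride at room temperature then has only to remove the aryl silyl ether, and the hemiaminal loses formaldehyde under the same basic conditions, giving 11.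

## Further compounds

F1 | step 3 | methyl 2-(1-{[2-(trimethylsilyl)ethoxy]methyl}-1H-pyrrol-2-yl)acetate | COC(=O)Cc1cccn1COCC[Si](C)(C)C
F2 | step 3 | 1-methoxy-2-(1-{[2-(trimethylsilyl)ethoxy]methyl}-1H-pyrrol-2-yl)-1-(triisopropylsilyloxy)ethene (alkene geometry not fixed) | COC(=Cc1cccn1COCC[Si](C)(C)C)O[Si](C(C)C)(C(C)C)C(C)C
F3 | step 2 | 1-{[2-(trimethylsilyl)ethoxy]methyl}-1H-pyrrole-2-carbaldehyde | O=Cc1cccn1COCC[Si](C)(C)C
F4 | step 2 | 2-ethynyl-1-{[2-(trimethylsilyl)ethoxy]methyl}-1H-pyrrole | C#Cc1cccn1COCC[Si](C)(C)C
F5 | step 4 | 2,4-dibromo-6-(1H-pyrrol-2-yl)phenol | Oc1c(Br)cc(Br)cc1-c1ccc[nH]1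
F6 | step 5 | {2,3,4-tribromo-5-[3,5-dibromo-2-(triisopropylsilyloxy)phenyl]-1H-pyrrol-1-yl}methanol | OCn1c(Br)c(Br)c(Br)c1-c1cc(Br)cc(Br)c1O[Si](C(C)C)(C(C)C)C(C)C
A1 | alternative 1 | (1-tert-butoxycarbonyl-1H-pyrrol-2-yl)boronic acid | CC(C)(C)OC(=O)n1cccc1B(O)O
A2 | alternative 1 | 2-bromoanisole | COc1ccccc1Br
A3 | alternative 1 | tert-butyl 2-(2-methoxyphenyl)-1H-pyrrole-1-carboxylate | COc1ccccc1-c1cccn1C(=O)OC(C)(C)C
A4 | alternative 1 | 2-(1H-pyrrol-2-yl)phenol | Oc1ccccc1-c1ccc[nH]1
A5 | alternative 2 | 4-(3,5-dibromo-2-methoxyphenyl)-4-oxobutanal | COc1c(Br)cc(Br)cc1C(=O)CCC=O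
A6 | alternative 2 | 2-(3,5-dibromo-2-methoxyphenyl)-1H-pyrrole | COc1c(Br)cc(Br)cc1-c1ccc[nH]1
A7 | alternative 3 | 2,4-dibromophenol | Oc1ccc(Br)cc1Br
A8 | alternative 3 | 2,3,4-tribromo-1H-pyrrole | Brc1c[nH]c(Br)c1Br
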